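Numbering the 1,2-dioxane O1–O2–C3(CH2CO2Me)–C4–C5–C6(OMe), the route cuts C4–C5, the one ring bond whose two carbons each neighbour a peroxide-bearing carbon, so the ring is treated as an O–O-tethered pair of allylic centres. Ring-closing metathesis of an acyclic mixed peroxyketal, vinyl on C6 and propenyl on C3, should form C4=C5 and the peroxide ring in one operation; diimide then saturates it. C3 is set beforehand by amine-catalysed asymmetric peroxidation of sorbaldehyde, C6 afterwards by anomeric equilibration in acidic methanol, and the enediyne chain is completed last by Sonogashira coupling.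

Key step: step 6

Remark: the catalyst enantiomer in step 4 is chosen from the usual steric shielding model of diarylprolinol silyl ethers; if the first run shows the opposite sense, the (S)-catalyst is used with no other change.

Step 1
Reactants: 1 ethynyltriisopropylsilane; 2 1,3-dibromopropane
Product: 4 (5-bromopent-1-yn-1-yl)triisopropylsilane, via lithium (triisopropylsilyl)acetylide 3 (not isolated)
Conditions: n-BuLi, THF, −78 °C → 0 °C; then 2 (4 equiv), DMPU, 0 °C → rt
Reagents that add atoms: none
Why: SN2 alkylation of a lithium acetylide with a primary dibromide, the excess of 2 holding back double alkylation.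

Step 2
Reactants: 5 methoxyallene (1-methoxypropa-1,2-diene); 4
Product: 7 (6-methoxyocta-6,7-dien-1-yn-1-yl)triisopropylsilane, via 1-lithio-1-methoxyallene 6 (not isolated)
Conditions: 5, n-BuLi, THF, −40 °C; then 4, −40 °C → rt
Reagents that add atoms: none
Why: α-lithiation of methoxyallene at the oxygen-bearing carbon and SN2 alkylation with the primary bromide is the standard entry to 1-alkyl-1-methoxyallenes.

Step 3
Reactants: 7
Product: 8 rac-(6-hydroperoxy-6-methoxyoct-7-en-1-yn-1-yl)triisopropylsilane
Conditions: H2O2 (anhydrous, in Et2O, 5 equiv), PPTS (cat.), Et2O, −20 °C → 0 °C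
Reagents that add atoms: hydrogen peroxide, OO
Why: acid-catalysed perhydration of an enol ether, in which protonation of the central allene carbon gives a vinyl-substituted oxocarbenium ion that excess H2O2 should capture at the oxygen-bearing carbon, as alcohols do with alkoxyallenes, to give the racemic α-methoxy allylic hydroperoxide.

Step 4
Reactants: 8; 9 (2E,4E)-hexa-2,4-dienal (sorbaldehyde)
Product: 11 (3R,4E)-3-{[3-methoxy-8-(triisopropylsilyl)oct-1-en-7-yn-3-yl]peroxy}hex-4-enoic acid (both epimers at the ketal carbon), via β-peroxy aldehyde 10 (not isolated)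
Conditions: (R)-2-{bis[3,5-bis(trifluoromethyl)phenyl][(trimethylsilyl)oxy]methyl}pyrrolidine (10 mol%), toluene, 0 °C; then NaClO2, NaH2PO4, 2-methylbut-2-ene, t-BuOH/H2O, 0 °C
Reagents that add atoms: sodium chlorite, [Na+].[O-]Cl=O
Why: iminium-catalysed asymmetric oxa-Michael addition of a tertiary α-methoxy hydroperoxide to an enal (β-peroxidation) followed in the same flask by Pinnick oxidation; the diaryl(silyloxy)methyl group of the catalyst shields one face of the s-trans E-iminium ion so that 1,4-addition to the open face should set C3 as R, while the ketal carbon is carried as both epimers.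

Step 5
Reactants: 11
Product: 12 methyl (3R,4E)-3-{[3-methoxy-8-(triisopropylsilyl)oct-1-en-7-yn-3-yl]peroxy}hex-4-enoate (both epimers at the ketal carbon)
Conditions: TMSCHN2, toluene/MeOH, 0 °C
Reagents that add atoms: (trimethylsilyl)diazomethane, C[Si](C)(C)C=[N+]=[N-]
Why: methyl ester formation with a diazoalkane under neutral conditions that leave the acid-labile allylic peroxyketal and the base-sensitive β-peroxy carbonyl unit untouched.

Step 6
Reactants: 12
Product: 13 methyl 2-[(3R)-6-methoxy-6-[5-(triisopropylsilyl)pent-4-yn-1-yl]-3,6-dihydro-1,2-dioxin-3-yl]acetate (both C6 epimers)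
Conditions: second-generation Grubbs catalyst RuCl2(=CHPh)(PCy3)(H2IMes) (10 mol%), CH2Cl2 (5 mM), 40 °C
Reagents that add atoms: none
Why: Proposed new method: the ruthenium benzylidene should exchange onto one of the two allylic alkenes and the new alkylidene should then engage the other through a ruthenacyclobutane ([2+2] cycloaddition and cycloreversion), expelling propene and leaving the C4=C5 double bond. The closest known reaction types are ring-closing metathesis of mixed acrolein acetals of allylic alcohols to 2-alkoxy-3,6-dihydro-2H-pyrans and of N–O-tethered dienes to 3,6-dihydro-1,2-oxazines, together with cross-metathesis of alkenes that carry dialkyl peroxides, which shows that an O–O bond can survive ruthenium carbenes. The one ring closed is the six-membered 3,6-dihydro-1,2-dioxine, formed by ring-closing metathesis of a 1,7-diene whose tether is the C3–O–O–C6 unit, the gauche C–O–O–C dihedral angle holding the two alkenes close. No stereocenter is created, since C3 is carried unchanged from step 4 and both C6 epimers should cyclise, the ketal centre being corrected in step 8. The step needs chemoselectivity for the two alkenes over the O–O bond and the alkyne, which the bulky triisopropylsilyl cap (no enyne metathesis) and the fully alkylated peroxide should secure, and ring closure over oligomerisation, which high dilution and the favoured six-membered ring should secure.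

Step 7
Reactants: 13
Product: 14 methyl 2-[(3S)-6-methoxy-6-[5-(triisopropylsilyl)pent-4-yn-1-yl]-1,2-dioxan-3-yl]acetate (both C6 epimers)
Conditions: KO2CN=NCO2K, AcOH, CH2Cl2, 0 °C → rt
Reagents that add atoms: none
Why: diimide reduction, the standard peroxide-compatible alkene saturation, should deliver H2 in a concerted syn fashion to the cis-disubstituted ring alkene without O–O cleavage while the hindered silyl alkyne reacts more slowly; the C3 descriptor changes from R to S by the priority rules alone.

Step 8
Reactants: 14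
Product: 15 methyl 2-[(3S,6R)-6-methoxy-6-[5-(triisopropylsilyl)pent-4-yn-1-yl]-1,2-dioxan-3-yl]acetate
Conditions: CSA (cat.), MeOH, rt
Reagents that add atoms: methanol, CO
Why: acid-catalysed peroxyketal exchange under thermodynamic control, in which reversible ionisation at C6 should funnel both epimers into the chair with axial OMe (anomeric effect) and equatorial side chain and acetate arm, which is the cis 3S,6R isomer; C3 is not touched.

Step 9
Reactants: 15
Product: 17 methyl 2-[(3S,6R)-6-methoxy-6-(pent-4-yn-1-yl)-1,2-dioxan-3-yl]acetate, via silver acetylide 16 (not isolated)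
Conditions: AgF, MeOH/THF, rt, dark; then aq. HCl (1 M), 0 °C
Reagents that add atoms: none
Why: silver fluoride protodesilylation of the hindered alkynylsilane via the silver acetylide avoids basic fluoride, which could open the β-peroxy ester by retro-oxa-Michael reaction.

Step 10
Reactants: 18 dec-9-yn-1-ol
Product: 21 10-(trimethylsilyl)dec-9-yn-1-ol, via dilithio alkoxide acetylide 19 (not isolated), via bis-silylated ynol 20 (not isolated)
Conditions: n-BuLi (2.2 equiv), THF, −78 °C; TMSCl (2.3 equiv), −78 °C → rt; then aq. HCl (1 M), rt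
Reagents that add atoms: chlorotrimethylsilane, C[Si](C)(C)Cl
Why: double deprotonation and silylation followed by selective acid hydrolysis of the labile O–Si bond leaves only the C-silylated alkyne.

Step 11
Reactants: 21
Product: 22 10-(trimethylsilyl)dec-9-ynal
Conditions: DMP, CH2Cl2, rt
Reagents that add atoms: none
Why: Dess–Martin oxidation takes the primary alcohol to the aldehyde under neutral conditions without over-oxidation.

Step 12
Reactants: 22
Product: 23 [(10E)-11-iodoundec-10-en-1-yn-1-yl]trimethylsilane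
Conditions: CrCl2, CHI3, THF, 0 °C → rt
Reagents that add atoms: iodoform, IC(I)I
Why: Takai olefination, in which the gem-dichromium species from CHI3 and CrCl2 adds to the aldehyde and eliminates to give the E-vinyl iodide.

Step 13
Reactants: 17; 23
Product: 24 methyl 2-[(3S,6R)-6-methoxy-6-[(6E)-16-(trimethylsilyl)hexadec-6-ene-4,15-diyn-1-yl]-1,2-dioxan-3-yl]acetate
Conditions: Pd(PPh3)4 (5 mol%), CuI (10 mol%), Et3N, THF, rt
Reagents that add atoms: none
Why: Sonogashira coupling joins the terminal alkyne to the vinyl iodide with retention of the E geometry under conditions mild enough for a dialkyl peroxide, and the silyl cap keeps the distal alkyne out of the coupling.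

Step 14
Reactants: 24
Product: 25 methyl 2-[(3S,6R)-6-[(6E)-hexadec-6-ene-4,15-diyn-1-yl]-6-methoxy-1,2-dioxan-3-yl]acetate (target)
Conditions: AgNO3 (cat.), acetone/H2O, rt
Reagents that add atoms: none
Why: silver-catalysed protodesilylation of the alkynylsilane in aqueous acetone is neutral and should spare the peroxide, the ester and the enyne.

Compound list
1 | ethynyltriisopropylsilane | C#C[Si](C(C)C)(C(C)C)C(C)C | starting material
2 | 1,3-dibromopropane | BrCCCBr | starting material
3 | lithium (triisopropylsilyl)acetylide | [Li]C#C[Si](C(C)C)(C(C)C)C(C)C | intermediate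
4 | (5-bromopent-1-yn-1-yl)triisopropylsilane | BrCCCC#C[Si](C(C)C)(C(C)C)C(C)C | intermediate
5 | methoxyallene (1-methoxypropa-1,2-diene) | COC=C=C | starting material
6 | 1-lithio-1-methoxyallene | [Li]C(OC)=C=C | intermediate
7 | (6-methoxyocta-6,7-dien-1-yn-1-yl)triisopropylsilane | C=C=C(OC)CCCC#C[Si](C(C)C)(C(C)C)C(C)C | intermediate
8 | rac-(6-hydroperoxy-6-methoxyoct-7-en-1-yn-1-yl)triisopropylsilane | C=CC(OC)(OO)CCCC#C[Si](C(C)C)(C(C)C)C(C)C | intermediate
9 | (2E,4E)-hexa-2,4-dienal (sorbaldehyde) | C/C=C/C=C/C=O | starting material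
10 | (3R,4E)-3-{[3-methoxy-8-(triisopropylsilyl)oct-1-en-7-yn-3-yl]peroxy}hex-4-enal (both epimers at the ketal carbon) | C/C=C/[C@@H](CC=O)OOC(OC)(C=C)CCCC#C[Si](C(C)C)(C(C)C)C(C)C | intermediate
11 | (3R,4E)-3-{[3-methoxy-8-(triisopropylsilyl)oct-1-en-7-yn-3-yl]peroxy}hex-4-enoic acid (both epimers at the ketal carbon) | C/C=C/[C@@H](CC(=O)O)OOC(OC)(C=C)CCCC#C[Si](C(C)C)(C(C)C)C(C)C | intermediate
12 | methyl (3R,4E)-3-{[3-methoxy-8-(triisopropylsilyl)oct-1-en-7-yn-3-yl]peroxy}hex-4-enoate (both epimers at the ketal carbon) | C/C=C/[C@@H](CC(=O)OC)OOC(OC)(C=C)CCCC#C[Si](C(C)C)(C(C)C)C(C)C | intermediate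
13 | methyl 2-[(3R)-6-methoxy-6-[5-(triisopropylsilyl)pent-4-yn-1-yl]-3,6-dihydro-1,2-dioxin-3-yl]acetate (both C6 epimers) | COC(=O)C[C@@H]1C=CC(OC)(CCCC#C[Si](C(C)C)(C(C)C)C(C)C)OO1 | intermediate
14 | methyl 2-[(3S)-6-methoxy-6-[5-(triisopropylsilyl)pent-4-yn-1-yl]-1,2-dioxan-3-yl]acetate (both C6 epimers) | COC(=O)C[C@@H]1CCC(OC)(CCCC#C[Si](C(C)C)(C(C)C)C(C)C)OO1 | intermediate
15 | methyl 2-[(3S,6R)-6-methoxy-6-[5-(triisopropylsilyl)pent-4-yn-1-yl]-1,2-dioxan-3-yl]acetate | CC(C)[Si](C(C)C)(C(C)C)C#CCCC[C@]1(OC)CC[C@@H](CC(=O)OC)OO1 | intermediate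
16 | silver acetylide of 17 | [Ag]C#CCCC[C@]1(OC)CC[C@@H](CC(=O)OC)OO1 | intermediate
17 | methyl 2-[(3S,6R)-6-methoxy-6-(pent-4-yn-1-yl)-1,2-dioxan-3-yl]acetate | C#CCCC[C@]1(OC)CC[C@@H](CC(=O)OC)OO1 | intermediate
18 | dec-9-yn-1-ol | C#CCCCCCCCCO | starting material
19 | dilithio alkoxide acetylide of dec-9-yn-1-ol | [Li]C#CCCCCCCCCO[Li] | intermediate
20 | trimethyl{[10-(trimethylsilyl)dec-9-yn-1-yl]oxy}silane | C[Si](C)(C)C#CCCCCCCCCO[Si](C)(C)C | intermediate
21 | 10-(trimethylsilyl)dec-9-yn-1-ol | C[Si](C)(C)C#CCCCCCCCCO | intermediate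
22 | 10-(trimethylsilyl)dec-9-ynal | C[Si](C)(C)C#CCCCCCCCC=O | intermediate
23 | [(10E)-11-iodoundec-10-en-1-yn-1-yl]trimethylsilane | C[Si](C)(C)C#CCCCCCCC/C=C/I | intermediate
24 | methyl 2-[(3S,6R)-6-methoxy-6-[(6E)-16-(trimethylsilyl)hexadec-6-ene-4,15-diyn-1-yl]-1,2-dioxan-3-yl]acetate | C[Si](C)(C)C#CCCCCCCC/C=C/C#CCCC[C@]1(OC)CC[C@@H](CC(=O)OC)OO1 | intermediate
25 | methyl 2-[(3S,6R)-6-[(6E)-hexadec-6-ene-4,15-diyn-1-yl]-6-methoxy-1,2-dioxan-3-yl]acetate | C#CCCCCCCC/C=C/C#CCCC[C@]1(OC)CC[C@@H](CC(=O)OC)OO1 | target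

Total step count: 14. Longest linear sequence: 11 steps (steps 1–9, 13 and 14); steps 10–12 build the vinyl iodide in parallel.

Steps most likely to fail

Step 6 (ring-closing metathesis). The ruthenium alkylidene may be consumed by the O–O bond, or may fail to initiate at either hindered allylic alkene, so that no ring closes. The fallback uses known chemistry, sets out from bromide 4 and rejoins the route at 14. The Grignard reagent of 4 (Mg, THF) is added to pent-4-enenitrile and the imine hydrolysed with aqueous HCl to 10-(triisopropylsilyl)dec-1-en-9-yn-5-one F1. Wittig methylenation (Ph3P=CH2) gives the diene (6-methylidenedec-9-en-1-yn-1-yl)triisopropylsilane F2. Cross-metathesis of its monosubstituted alkene with crotonaldehyde (second-generation Grubbs catalyst) gives (2E)-6-methylidene-11-(triisopropylsilyl)undec-2-en-10-ynal F3. Ozonolysis in CH2Cl2/MeOH at −78 °C, selective for the electron-rich 1,1-disubstituted alkene, gives the α-methoxy hydroperoxide rac-(2E)-6-hydroperoxy-6-methoxy-11-(triisopropylsilyl)undec-2-en-10-ynal F4. The (R)-diarylprolinol silyl ether of step 4 then closes the ring by intramolecular 6-exo oxa-Michael addition to 2-[(3S)-6-methoxy-6-[5-(triisopropylsilyl)pent-4-yn-1-yl]-1,2-dioxan-3-yl]acetaldehyde F5. Pinnick oxidation gives the acid 2-[(3S)-6-methoxy-6-[5-(triisopropylsilyl)pent-4-yn-1-yl]-1,2-dioxan-3-yl]acetic acid F6, and (trimethylsilyl)diazomethane gives 14. This fallback closes the ring through the O2–C3 bond and gives up the metathesis closure.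

Step 4 (asymmetric peroxidation). 1,6-Addition to the vinylogous iminium ion, or collapse of the β-peroxy enamine to the epoxy aldehyde, may compete with 1,4-peroxidation, and the hindered hydroperoxide may add with poor facial selectivity. The fallback sets out from 8 and rejoins at 13. In place of 9 it uses (2E)-5-methylhexa-2,4-dienal F7, made by Wittig reaction of 3-methylbut-2-enal with (triphenylphosphoranylidene)acetaldehyde; its fully substituted δ-carbon should be closed to 1,6-attack. The same catalyst gives (3R)-3-{[3-methoxy-8-(triisopropylsilyl)oct-1-en-7-yn-3-yl]peroxy}-5-methylhex-4-enal F8. Pinnick oxidation gives (3R)-3-{[3-methoxy-8-(triisopropylsilyl)oct-1-en-7-yn-3-yl]peroxy}-5-methylhex-4-enoic acid F9, and (trimethylsilyl)diazomethane its methyl ester F10. Ring-closing metathesis of F10 with loss of 2-methylpropene then gives 13.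

Step 3 (hydroperoxy ketal formation). Double addition of H2O2, capture of the allyl cation at its far end, or decomposition of the doubly activated hydroperoxide 8 on isolation may prevent its use. The fallback reverses the order of the two C–O bond formations, setting out from 9 and rejoining at 12. Ozonolysis of 2,3-dimethylbut-2-ene in methanol gives 2-hydroperoxy-2-methoxypropane F11. Amine-catalysed peroxidation of 9 with F11 (catalyst of step 4) gives (3R,4E)-3-[(2-methoxypropan-2-yl)peroxy]hex-4-enal F12. Pinnick oxidation gives (3R,4E)-3-[(2-methoxypropan-2-yl)peroxy]hex-4-enoic acid F13, and (trimethylsilyl)diazomethane its methyl ester F14. Aqueous acetic acid in THF removes the 2-methoxypropan-2-yl group to give methyl (3R,4E)-3-hydroperoxyhex-4-enoate F15. PPTS-catalysed addition of F15 to allene 7 in CH2Cl2 at 0 °C gives 12 directly, without free 8.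

Further compounds
F1 | step 6 | 10-(triisopropylsilyl)dec-1-en-9-yn-5-one | C=CCCC(=O)CCCC#C[Si](C(C)C)(C(C)C)C(C)C
F2 | step 6 | (6-methylidenedec-9-en-1-yn-1-yl)triisopropylsilane | C=CCCC(=C)CCCC#C[Si](C(C)C)(C(C)C)C(C)C
F3 | step 6 | (2E)-6-methylidene-11-(triisopropylsilyl)undec-2-en-10-ynal | O=C/C=C/CCC(=C)CCCC#C[Si](C(C)C)(C(C)C)C(C)C
F4 | step 6 | rac-(2E)-6-hydroperoxy-6-methoxy-11-(triisopropylsilyl)undec-2-en-10-ynal | O=C/C=C/CCC(OC)(OO)CCCC#C[Si](C(C)C)(C(C)C)C(C)C
F5 | step 6 | 2-[(3S)-6-methoxy-6-[5-(triisopropylsilyl)pent-4-yn-1-yl]-1,2-dioxan-3-yl]acetaldehyde (both C6 epimers) | O=CC[C@@H]1CCC(OC)(CCCC#C[Si](C(C)C)(C(C)C)C(C)C)OO1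
F6 | step 6 | 2-[(3S)-6-methoxy-6-[5-(triisopropylsilyl)pent-4-yn-1-yl]-1,2-dioxan-3-yl]acetic acid (both C6 epimers) | OC(=O)C[C@@H]1CCC(OC)(CCCC#C[Si](C(C)C)(C(C)C)C(C)C)OO1
F7 | step 4 | (2E)-5-methylhexa-2,4-dienal | CC(C)=C/C=C/C=O
F8 | step 4 | (3R)-3-{[3-methoxy-8-(triisopropylsilyl)oct-1-en-7-yn-3-yl]peroxy}-5-methylhex-4-enal (both epimers at the ketal carbon) | CC(C)=C[C@@H](CC=O)OOC(OC)(C=C)CCCC#C[Si](C(C)C)(C(C)C)C(C)C
F9 | step 4 | (3R)-3-{[3-methoxy-8-(triisopropylsilyl)oct-1-en-7-yn-3-yl]peroxy}-5-methylhex-4-enoic acid (both epimers at the ketal carbon) | CC(C)=C[C@@H](CC(=O)O)OOC(OC)(C=C)CCCC#C[Si](C(C)C)(C(C)C)C(C)C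
F10 | step 4 | methyl (3R)-3-{[3-methoxy-8-(triisopropylsilyl)oct-1-en-7-yn-3-yl]peroxy}-5-methylhex-4-enoate (both epimers at the ketal carbon) | CC(C)=C[C@@H](CC(=O)OC)OOC(OC)(C=C)CCCC#C[Si](C(C)C)(C(C)C)C(C)C
F11 | step 3 | 2-hydroperoxy-2-methoxypropane | COC(C)(C)OO
F12 | step 3 | (3R,4E)-3-[(2-methoxypropan-2-yl)peroxy]hex-4-enal | C/C=C/[C@@H](CC=O)OOC(C)(C)OC
F13 | step 3 | (3R,4E)-3-[(2-methoxypropan-2-yl)peroxy]hex-4-enoic acid | C/C=C/[C@@H](CC(=O)O)OOC(C)(C)OC
F14 | step 3 | methyl (3R,4E)-3-[(2-methoxypropan-2-yl)peroxy]hex-4-enoate | C/C=C/[C@@H](CC(=O)OC)OOC(C)(C)OC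
F15 | step 3 | methyl (3R,4E)-3-hydroperoxyhex-4-enoate | C/C=C/[C@@H](CC(=O)OC)OO
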